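## The problem

The target is a germacranolide. Ring carbons are numbered C1–C10; C11 is on C7, C12 is the lactone carbonyl, C13 the exocyclic methylene carbon, C14 the methyl on C10 and C15 the methyl on C4. The configuration is 1R,3R,6S,7R,8S,10S.

- **Ring system.** A ten-membered carbocycle is cis-fused at C6–C7 to an α-methylene-γ-butyrolactone. It carries a cis-epoxide at C1–C10, an acetate at C3, a Z-trisubstituted alkene C4=C5 and an isovalerate at C8. Direct closure of such a ring is penalised by entropy and transannular strain, and both ring alkenes (C4=C5, and the C1=C10 alkene behind the epoxide) must be Z.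
- **Stereocentres.** C6 and C7 are contiguous and cis, and are best set on a small rigid ring. C8 is next to C7, trans to the C7 side chain and 1,3-anti to the C6 oxygen. C3 and the epoxide are remote and sit on a mobile ring, so they need reagent control or a clear steric argument.
- **Sensitive groups.** The methylene lactone (Michael acceptor), the epoxide (acid-labile, prone to transannular opening) and two different esters, one allylic, rule out strong acid, base and nucleophiles late in the route. O8 must be acylated before the lactone is closed, otherwise an 8,12-olide competes.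
- **Enabling feature.** C3 and C8 both bear oxygen and face each other across the ring (1,6 along either arc). A C3–C8 bond, absent from the target, turns the macrocycle into a bicyclo[4.4.0]decadiene. Ring A (C3–C4–C5–C6–C7–C8) then holds C4=C5 and ring B (C3–C2–C1–C10–C9–C8) holds C1=C10, so both alkenes are Z by necessity and C6/C7 sit on a cyclohexene. Oxidative scission of a C3,C8-diol returns the ten-membered ring with a ketone at exactly the two carbons that need oxygen.

## Retrosynthesis

**Epoxide last (31 ⇒ 30).** The two C–O bonds of the epoxide are cut first. An epoxide carried through the ring opening would sit β,γ to both new ketones and open by elimination. In triene lactone 30 only C1=C10 is electron-rich, and the acyloxy groups at C3 and C8 flank it on the same face, so the forward step needs one chemoselective, face-selective peracid epoxidation.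

**Lactone (30 ⇒ 27 ⇒ 26).** The O6–C12 bond and the C12 oxidation level are removed, giving diol 27 and its bis-silyl ether 26. A free C12 acid or ester would not survive the organometallic steps, and a C6 hydroxyl cannot be free while C3 is a ketone. The forward reaction is an oxidative lactonisation of a 1,4-diol, which is unambiguous because O8 already carries its ester.

**C3 and C8 esters (26 ⇒ 25 ⇒ 24 ⇒ 22 ⇒ 21).** Both acyloxy carbons are traced to ketones in dione 21. C3, an α-substituted enone carbonyl, is a standard substrate for oxazaborolidine-controlled reduction (25, then 26). C8 is reduced first, chemoselectively; hydride is expected on the face away from the C7 side chain and the C6 silyloxy group, giving alcohol 22 with the wrong configuration, so the ester is put on with inversion (24). This costs no extra step compared with reduction and acylation.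

**Key disconnection (21 ⇒ 19).** A C3–C8 bond is added in the retrosynthetic sense, making 21 the glycol-cleavage product of bicyclic cis-diol 19. Against macrolactonisation-type closures, metathesis or Nozaki–Hiyama–Kishi closure of the ten-membered ring, this cut forms no bond in the ring-forming step, fixes both alkene geometries and leaves C6 and C7 on a six-membered ring. The forward step needs only a diol that can chelate lead, and a product kept neutral.

**C6 carbinol (19 ⇒ 18 ⇒ 17).** The silyl ether and the C6–H bond are removed to give enone 17. C6 is carried at the ketone level because the oxidation pattern then maps onto a quinone monoketal. The forward reduction must place the hydroxyl cis to the C7 side chain.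

**Ring B (17 ⇒ 16 ⇒ 15 ⇒ 13).** Ring B is opened at C1=C10 (ring-closing metathesis of allyl on C3 and methallyl on C8 in 15), and C2–C3 is cut (allylmagnesium bromide 14 on ketone 13). A Diels–Alder construction with isoprene would need a tetrasubstituted, doubly oxygenated dienophile. Metathesis places the methyl on C10 unambiguously and gives the Z alkene in a six-membered ring.

**C8 carbinol (13 ⇒ 10 ⇒ 9 ⇒ 7).** The C8–C9 bond (methallyl bromide 11) and the C8–O bond are cut, oxygen first in the forward direction.

- Oxygen first, carbon second: both enter anti to the C7 side chain, so O8 ends cis to it and axial. The allyl reagent then adds anti to O8 and the diol is cis.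
- The reverse order would put the methallyl group axial, steer the allyl group to the other face and give a trans-diaxial diol that cannot chelate lead.
- The price is one protecting step (9 to 10). The group is lost without a separate step in the later ketal hydrolysis.

**Ring A and the only external stereocontrol (7 ⇒ 2 + 6).** The C7–C11 bond is cut by rhodium-catalysed asymmetric conjugate addition of alkenyl trifluoroborate 6 to quinone monoketal 2. The monoketal comes in one step from phenol 1, and 6 in two steps from 2-bromoallyl alcohol 3 via silyl ether 4. C3 and C6 are delivered at the ketone level, differentiated, and every later stereocentre is derived from C7.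

## Roads not taken

**Alternative 1: Wittig–Still ring contraction.** The cut is C7–C8. Tin–lithium exchange in the thirteen-membered α-stannyl ether A1 would trigger a [2,3] shift to A2, the ten-membered C8 alcohol fused to a 3-methylenetetrahydrofuran.

- Merits: one step makes the C7–C8 bond, the exocyclic C11=C13 alkene and a free C8 hydroxyl that is alone in the molecule. Here this road is better than the chosen plan, which must tell two ketones apart and invert C8.
- Weak points: A1 needs both Z-trisubstituted alkenes from acyclic olefinations, a thirteen-membered ring closure and a configured α-alkoxystannane. The C7/C8 relationship depends on a macrocyclic transition state, and [1,2] shift competes. A2 holds C12 at the ether level, so a late allylic oxidation beside three alkenes is needed.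
- Comparison: the chosen plan offers alkene geometry by ring size, no macrocyclisation and C6/C7 set on a cyclohexene.

**Alternative 2: Grob fragmentation.** The cut is the C6–C10 bond of hydroazulene mesylate A3. Its C6 alkoxide would fragment to cyclodecadienone A4, with C1=C10 formed stereospecifically.

- Merits: only one ketone appears, and C3 and C8 arrive as configured, orthogonally protected carbinols. In this respect it is superior to the chosen plan.
- Weak points: A4 has no substituent at C7. The C11–C13 unit, the C7 stereocentre and the cis C6 carbinol would all have to be set on the mobile ten-membered ring, by enolate chemistry next to a conjugated ketone. A3 needs five stereocentres, one quaternary, with the leaving group antiperiplanar to the ring-fusion bond.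
- Comparison: the chosen plan spends two late reductions but settles C6, C7 and the whole side chain before the ring is opened.

**Alternative 3: Anionic oxy-Cope expansion.** The C8–C9 bond forms while C1–C6 breaks. The potassium alkoxide of terpene-derived cyclohexenol A5 would rearrange to A6, the C6 ketone with C3 and C8 ethers.

- Merits: carbon–carbon bond formation and ring expansion in one mild step from the chiral pool. It probably reaches the bare ten-membered ring in fewer steps than the chosen plan.
- Weak points: a Z C1=C10 alkene requires the two alkenyl groups of A5 to be cis, so the alkenyl anion must add syn to the neighbouring isopropenyl group, and the chair must carry a ring carbon axial. C8 depends on a Z enol ether. Like A4, A6 lacks everything at C7.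
- Comparison: equal or better on ring formation, weaker where the target is hardest (C6, C7, lactone). The chosen plan forms no bond in its ring-forming step and so carries no geometric risk there.

Key step: step 13

Remark on the chemistry (assumption): descriptors in germacrane numbering are given in brackets. C3 and C8 of diol 19 become trigonal in step 13, so their configuration (3R,8S, both hydroxyls on the face of the C7 side chain) was chosen only because steps 7 and 8 deliver it reliably. The descriptor at C7 alternates between R and S along the route because substituent priorities change; the spatial arrangement does not.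

## Route

Step 1
Reactants: 1 4-methoxy-2-methylphenol
Product: 2 4,4-dimethoxy-2-methylcyclohexa-2,5-dien-1-one
Conditions: PhI(OAc)2, MeOH, 0 °C
Reagents that add atoms: methanol CO
Why: Oxidative dearomatisation of a para-methoxyphenol by a hypervalent iodine reagent, with methanol captured at the para carbon (quinone monoketal formation); no stereocentre is formed.

Step 2
Reactants: 3 2-bromoprop-2-en-1-ol
Product: 4 [(2-bromoprop-2-en-1-yl)oxy](tert-butyl)diphenylsilane
Conditions: TBDPSCl, imidazole, CH2Cl2, 0 °C → rt
Reagents that add atoms: tert-butyl(chloro)diphenylsilane CC(C)(C)[Si](Cl)(c1ccccc1)c1ccccc1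
Why: Imidazole-promoted silylation of a primary allylic alcohol; the robust silyl ether should survive every step up to the fluoride treatment of step 18.

Step 3
Reactants: 4 2-bromoallyl silyl ether
Product: 6 potassium {3-[(tert-butyldiphenylsilyl)oxy]prop-1-en-2-yl}trifluoroborate, via pinacol boronate 5 (not isolated)
Conditions: B2pin2, PdCl2(PPh3)2 (3 mol%), PPh3, KOPh, toluene, 50 °C; then KHF2, MeOH/H2O, rt
Reagents that add atoms: bis(pinacolato)diboron CC1(C)OB(OC1(C)C)B1OC(C)(C)C(C)(C)O1; potassium hydrogen difluoride [K+].F[H-]F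
Why: Miyaura borylation of a 1-alkenyl bromide (oxidative addition to zerovalent palladium, boryl transfer from the phenoxide-activated diboron, reductive elimination), then exchange of pinacol for fluoride to give the bench-stable trifluoroborate.

Step 4
Reactants: 2 quinone monoketal; 6 alkenyl trifluoroborate
Product: 7 (5S)-5-{3-[(tert-butyldiphenylsilyl)oxy]prop-1-en-2-yl}-4,4-dimethoxy-2-methylcyclohex-2-en-1-one [7S]
Conditions: [Rh(cod)2]BF4 (3 mol%), (S)-BINAP (3.3 mol%), Et3N, toluene/H2O, 25 → 50 °C
Reagents that add atoms: none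
Why: Hayashi–Miyaura reaction (asymmetric 1,4-addition of an alkenylboron reagent under monovalent rhodium catalysis) on a cyclohexadienone; the alkenylrhodium species should add only to the unsubstituted enone, the α-methyl enone being far slower. By the established facial sense for cyclohex-2-enones, (S)-BINAP is expected to set 7S; the antipodal ligand would be used if the sense proved opposite.

Step 5
Reactants: 7 ketone [7S]
Product: 9 (5R,6R)-5-{3-[(tert-butyldiphenylsilyl)oxy]prop-1-en-2-yl}-6-hydroxy-4,4-dimethoxy-2-methylcyclohex-2-en-1-one [7R,8R], via potassium enolate 8 (not isolated)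
Conditions: KN(SiMe3)2, THF, −78 °C; 2-(phenylsulfonyl)-3-phenyloxaziridine, −78 °C; aq. NH4Cl
Reagents that add atoms: 2-(phenylsulfonyl)-3-phenyloxaziridine O=S(=O)(N1OC1c1ccccc1)c1ccccc1
Why: Enolate hydroxylation with an N-sulfonyloxaziridine; only C8 is enolisable, and oxygen should enter anti to the C7 side chain. That configuration is immaterial because C8 is made planar again in step 7.

Step 6
Reactants: 9 α-hydroxy ketone
Product: 10 (5R,6R)-5-{3-[(tert-butyldiphenylsilyl)oxy]prop-1-en-2-yl}-4,4-dimethoxy-6-[(2-methoxypropan-2-yl)oxy]-2-methylcyclohex-2-en-1-one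
Conditions: 2-methoxypropene, PPTS (cat.), CH2Cl2, 0 °C; Et3N quench
Reagents that add atoms: 2-methoxypropene COC(C)=C
Why: Acid-catalysed addition of the alcohol to an enol ether (mixed-ketal protection); the group has no stereocentre, cannot migrate to the enolate oxygen as a silyl group could, and is lost in the hydrolysis of step 10.

Step 7
Reactants: 10 protected α-hydroxy ketone; 11 3-bromo-2-methylprop-1-ene
Product: 13 (5R,6S)-5-{3-[(tert-butyldiphenylsilyl)oxy]prop-1-en-2-yl}-4,4-dimethoxy-6-[(2-methoxypropan-2-yl)oxy]-2-methyl-6-(2-methylprop-2-en-1-yl)cyclohex-2-en-1-one [7R,8S], via lithium enolate 12 (not isolated)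
Conditions: LiN(iPr)2 (commercial solution), THF, −78 °C; 11, DMPU, −78 → −30 °C
Reagents that add atoms: none
Why: Alkylation of an α-alkoxy ketone enolate with an allylic bromide; with oxygen already on C8 the methallyl group should enter anti to the C7 side chain, leaving O8 cis and C9 trans to it (8S).

Step 8
Reactants: 13 ketone [7R,8S]; 14 allylmagnesium bromide
Product: 15 (1R,5R,6S)-5-{3-[(tert-butyldiphenylsilyl)oxy]prop-1-en-2-yl}-4,4-dimethoxy-6-[(2-methoxypropan-2-yl)oxy]-2-methyl-6-(2-methylprop-2-en-1-yl)-1-(prop-2-en-1-yl)cyclohex-2-en-1-ol [3R,7R,8S]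
Conditions: 14 (Et2O solution), THF, −78 °C; aq. NH4Cl
Reagents that add atoms: none
Why: 1,2-Addition of an allyl Grignard reagent to an enone carbonyl; in the half-chair with the C7 side chain and C9 pseudo-equatorial the C8–O bond is axial, and attack at C3 anti to that bond (Felkin–Anh sense, least torsional strain) puts C2 cis to C9 and O3 cis to O8 (3R).

Step 9
Reactants: 15 allyl/methallyl diene
Product: 16 (1R,4aR,8aS)-1-{3-[(tert-butyldiphenylsilyl)oxy]prop-1-en-2-yl}-2,2-dimethoxy-8a-[(2-methoxypropan-2-yl)oxy]-4,7-dimethyl-1,2,4a,5,8,8a-hexahydronaphthalen-4a-ol [3R,7R,8S]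
Conditions: second-generation Grubbs catalyst (5 mol%), CH2Cl2, 40 °C
Reagents that add atoms: none
Why: Ring-closing metathesis of the monosubstituted allyl group onto the 1,1-disubstituted methallyl group closes ring B as a cis-fused trisubstituted cyclohexene, so C1=C10 is Z by construction. The side-chain alkene is trans to the allyl group across ring A and more hindered, so it should not compete.

Step 10
Reactants: 16 bicyclic ketal
Product: 17 (1R,4aR,8aS)-1-{3-[(tert-butyldiphenylsilyl)oxy]prop-1-en-2-yl}-4a,8a-dihydroxy-4,7-dimethyl-4a,5,8,8a-tetrahydronaphthalen-2(1H)-one [3R,7R,8S]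
Conditions: PPTS, acetone/H2O (5:1), 40 °C
Reagents that add atoms: water O
Why: Mild acid hydrolysis of the allylic dimethyl ketal and of the mixed ketal on O8 in one operation; the C6 enone appears only now, when C8 is quaternary (no aromatisation) and C3 is no longer a carbonyl.

Step 11
Reactants: 17 enone diol
Product: 18 (1S,2S,4aR,8aS)-1-{3-[(tert-butyldiphenylsilyl)oxy]prop-1-en-2-yl}-4,7-dimethyl-1,2,4a,5,8,8a-hexahydronaphthalene-2,4a,8a-triol [3R,6S,7S,8S]
Conditions: LiBH(s-Bu)3, THF, −78 °C; aq. NH4Cl
Reagents that add atoms: none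
Why: 1,2-Reduction of a β,β-disubstituted cyclohexenone by a bulky trialkylborohydride; hydride should add to the face opposite to the C8 oxygen and the C7 side chain, giving the 6S alcohol cis to that side chain.

Step 12
Reactants: 18 triol
Product: 19 (1S,2S,4aR,8aS)-2-[(tert-butyldimethylsilyl)oxy]-1-{3-[(tert-butyldiphenylsilyl)oxy]prop-1-en-2-yl}-4,7-dimethyl-1,2,4a,5,8,8a-hexahydronaphthalene-4a,8a-diol [3R,6S,7S,8S]
Conditions: TBSOTf (1.1 equiv), 2,6-lutidine, CH2Cl2, −78 °C
Reagents that add atoms: tert-butyldimethylsilyl triflate CC(C)(C)[Si](C)(C)OS(=O)(=O)C(F)(F)F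
Why: Silylation of the only secondary hydroxyl at low temperature; the tertiary ring-fusion hydroxyls stay free. O6 must be masked because a free C6 hydroxyl would add to the C3 ketone of 21 across the Z alkene and dehydrate to a furan.

Step 13
Reactants: 19 bicyclic cis-diol
Product: 21 (4Z,1(10)Z,6S,7S)-6-[(tert-butyldimethylsilyl)oxy]-12-[(tert-butyldiphenylsilyl)oxy]germacra-1(10),4,11(13)-triene-3,8-dione, via cyclic lead diolate 20 (not isolated)
Conditions: Pb(OAc)4 (1.1 equiv), pyridine, CH2Cl2, −20 → 0 °C; cold filtration through Celite and neutral alumina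
Reagents that add atoms: none
Why: Criegee glycol cleavage: the cis-diol displaces two acetates on tetravalent lead to give the five-membered cyclic diester 20, which collapses in a concerted two-electron process; the C3–C8 bond breaks, both C–O bonds become carbonyls and lead leaves as divalent Pb(OAc)2. The closest known reaction type is the Pb(OAc)4 cleavage of cis-decalin-4a,8a-diols to cyclodecane-1,6-diones. No ring is closed by bond formation: the ten-membered ring appears because the bond shared by rings A and B is excised, so no cyclisation entropy or transannular strain is paid in a bond-forming transition state. No stereocentre is created; C6 and C7 are untouched, C3 and C8 become trigonal, and both alkenes keep the Z geometry imposed by the six-membered rings. The step needs chemoselectivity for the diol over three alkenes and an allylic silyl ether, which the cis-fusion secures by letting the diol chelate lead far faster than any other oxidation at this temperature. It also needs the dione to survive: pyridine buffers the acetic acid released, and the product, which could enolise at C7 or C9, undergo transannular aldol reaction or move C1=C10 into conjugation, is filtered cold and reduced at once.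

Step 14
Reactants: 21 dione
Product: 22 (4Z,1(10)Z,6S,7R,8R)-6-[(tert-butyldimethylsilyl)oxy]-12-[(tert-butyldiphenylsilyl)oxy]-8-hydroxygermacra-1(10),4,11(13)-trien-3-one
Conditions: NaBH4, MeOH/CH2Cl2 (1:1), −78 → −50 °C
Reagents that add atoms: none
Why: Chemoselective borohydride reduction of the saturated C8 ketone in the presence of the less electrophilic conjugated C3 ketone at low temperature; hydride is expected on the face opposite to the C7 side chain and the C6 silyloxy group, giving the 8R alcohol, the epimer required for an inverting esterification.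

Step 15
Reactants: 22 8R alcohol
Product: 24 (4Z,1(10)Z,6S,7R,8S)-6-[(tert-butyldimethylsilyl)oxy]-12-[(tert-butyldiphenylsilyl)oxy]-8-(3-methylbutanoyloxy)germacra-1(10),4,11(13)-trien-3-one, via oxyphosphonium salt 23 (not isolated)
Conditions: PPh3, DIAD, 3-methylbutanoic acid, toluene, 0 °C → rt
Reagents that add atoms: 3-methylbutanoic acid CC(C)CC(=O)O
Why: Mitsunobu esterification: the alcohol is activated as oxyphosphonium ion 23 and displaced by the carboxylate in an SN2 process, which installs the isovalerate and inverts C8 to 8S in one step.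

Step 16
Reactants: 24 enone ester
Product: 25 (4Z,1(10)Z,3R,6S,7R,8S)-6-[(tert-butyldimethylsilyl)oxy]-12-[(tert-butyldiphenylsilyl)oxy]-3-hydroxygermacra-1(10),4,11(13)-trien-8-yl 3-methylbutanoate
Conditions: (S)-2-methyl-CBS-oxazaborolidine (1 equiv), catecholborane, toluene, −78 °C; MeOH, pH 7 buffer
Reagents that add atoms: none
Why: Corey–Bakshi–Shibata reduction of an α-substituted enone: the C4 alkenyl side acts as the large group and the C2 methylene as the small one, so the (S)-catalyst should deliver hydride to give 3R under reagent control. Catecholborane at −78 °C reduces neither esters nor alkenes.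

Step 17
Reactants: 25 allylic alcohol
Product: 26 (4Z,1(10)Z,3R,6S,7R,8S)-3-acetoxy-6-[(tert-butyldimethylsilyl)oxy]-12-[(tert-butyldiphenylsilyl)oxy]germacra-1(10),4,11(13)-trien-8-yl 3-methylbutanoate
Conditions: Ac2O, pyridine, DMAP (cat.), CH2Cl2, 0 °C
Reagents that add atoms: acetic anhydride CC(=O)OC(C)=O
Why: DMAP-catalysed acylation of a secondary allylic alcohol; no stereocentre is touched.

Step 18
Reactants: 26 bis-silyl ether
Product: 27 (4Z,1(10)Z,3R,6S,7S,8S)-3-acetoxy-6,12-dihydroxygermacra-1(10),4,11(13)-trien-8-yl 3-methylbutanoate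
Conditions: Bu4NF, AcOH (1:1), THF, 0 °C → rt
Reagents that add atoms: none
Why: Fluoride-mediated cleavage of both silyl ethers, buffered with acetic acid so that neither ester should migrate or hydrolyse.

Step 19
Reactants: 27 diol
Product: 30 (4Z,1(10)Z,3R,6S,7R,8S)-3-acetoxy-8-(3-methylbutanoyloxy)germacra-1(10),4,11(13)-trien-12,6-olide, via hydroxy enal 28 (not isolated), via lactol 29 (not isolated)
Conditions: TEMPO (20 mol%), PhI(OAc)2 (2.5 equiv), CH2Cl2, rt
Reagents that add atoms: none
Why: Oxoammonium-mediated oxidation: the primary allylic alcohol is oxidised to enal 28 much faster than the secondary one, the C6 hydroxyl closes to the cis-fused five-membered lactol 29, and a second oxidation gives the α-methylene lactone. Because O8 is already acylated, only the 6,12-olide can form.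

Step 20
Reactants: 30 triene lactone
Product: 31 CNP0157657.2, (1R,3R,6S,7R,8S,10S,4Z)-3-acetoxy-1,10-epoxy-8-(3-methylbutanoyloxy)germacra-4,11(13)-dien-12,6-olide
Conditions: mCPBA, NaHCO3, CH2Cl2, 0 °C
Reagents that add atoms: 3-chloroperoxybenzoic acid OOC(=O)c1cccc(Cl)c1
Why: Prilezhaev epoxidation: C1=C10 is the only electron-rich alkene (C4=C5 carries two allylic acyloxy groups, C11=C13 is conjugated to the lactone). The peracid should approach anti to the acyloxy groups at C3 and C8, which flank the alkene on the same face, giving the 1R,10S cis-epoxide.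

## Compound list

1 | 4-methoxy-2-methylphenol | COc1ccc(O)c(C)c1 | starting material
2 | 4,4-dimethoxy-2-methylcyclohexa-2,5-dien-1-one | COC1(OC)C=CC(=O)C(C)=C1 | intermediate
3 | 2-bromoprop-2-en-1-ol | OCC(Br)=C | starting material
4 | [(2-bromoprop-2-en-1-yl)oxy](tert-butyl)diphenylsilane | C=C(Br)CO[Si](c1ccccc1)(c2ccccc2)C(C)(C)C | intermediate
5 | tert-butyldiphenyl{[2-(4,4,5,5-tetramethyl-1,3,2-dioxaborolan-2-yl)prop-2-en-1-yl]oxy}silane | C=C(CO[Si](c1ccccc1)(c2ccccc2)C(C)(C)C)B3OC(C)(C)C(C)(C)O3 | intermediate
6 | potassium {3-[(tert-butyldiphenylsilyl)oxy]prop-1-en-2-yl}trifluoroborate | [K+].F[B-](F)(F)C(=C)CO[Si](c1ccccc1)(c2ccccc2)C(C)(C)C | intermediate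
7 | (5S)-5-{3-[(tert-butyldiphenylsilyl)oxy]prop-1-en-2-yl}-4,4-dimethoxy-2-methylcyclohex-2-en-1-one | C=C(CO[Si](c1ccccc1)(c2ccccc2)C(C)(C)C)[C@@H]3CC(=O)C(C)=CC3(OC)OC | intermediate
8 | potassium dienolate of 7 (O– on C3, C3=C8) | [K+].C=C(CO[Si](c1ccccc1)(c2ccccc2)C(C)(C)C)[C@@H]3C=C([O-])C(C)=CC3(OC)OC | intermediate
9 | (5R,6R)-5-{3-[(tert-butyldiphenylsilyl)oxy]prop-1-en-2-yl}-6-hydroxy-4,4-dimethoxy-2-methylcyclohex-2-en-1-one | C=C(CO[Si](c1ccccc1)(c2ccccc2)C(C)(C)C)[C@@H]3[C@@H](O)C(=O)C(C)=CC3(OC)OC | intermediate
10 | (5R,6R)-5-{3-[(tert-butyldiphenylsilyl)oxy]prop-1-en-2-yl}-4,4-dimethoxy-6-[(2-methoxypropan-2-yl)oxy]-2-methylcyclohex-2-en-1-one | C=C(CO[Si](c1ccccc1)(c2ccccc2)C(C)(C)C)[C@@H]3[C@@H](OC(C)(C)OC)C(=O)C(C)=CC3(OC)OC | intermediate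
11 | 3-bromo-2-methylprop-1-ene | CC(=C)CBr | starting material
12 | lithium enolate of 10 (O– on C3, C3=C8) | [Li+].C=C(CO[Si](c1ccccc1)(c2ccccc2)C(C)(C)C)[C@@H]3C(OC(C)(C)OC)=C([O-])C(C)=CC3(OC)OC | intermediate
13 | (5R,6S)-5-{3-[(tert-butyldiphenylsilyl)oxy]prop-1-en-2-yl}-4,4-dimethoxy-6-[(2-methoxypropan-2-yl)oxy]-2-methyl-6-(2-methylprop-2-en-1-yl)cyclohex-2-en-1-one | C=C(CO[Si](c1ccccc1)(c2ccccc2)C(C)(C)C)[C@@H]3[C@@](OC(C)(C)OC)(CC(C)=C)C(=O)C(C)=CC3(OC)OC | intermediate
14 | allylmagnesium bromide | C=CC[Mg]Br | starting material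
15 | (1R,5R,6S)-5-{3-[(tert-butyldiphenylsilyl)oxy]prop-1-en-2-yl}-4,4-dimethoxy-6-[(2-methoxypropan-2-yl)oxy]-2-methyl-6-(2-methylprop-2-en-1-yl)-1-(prop-2-en-1-yl)cyclohex-2-en-1-ol | C=C(CO[Si](c1ccccc1)(c2ccccc2)C(C)(C)C)[C@@H]3[C@@](OC(C)(C)OC)(CC(C)=C)[C@@](O)(CC=C)C(C)=CC3(OC)OC | intermediate
16 | (1R,4aR,8aS)-1-{3-[(tert-butyldiphenylsilyl)oxy]prop-1-en-2-yl}-2,2-dimethoxy-8a-[(2-methoxypropan-2-yl)oxy]-4,7-dimethyl-1,2,4a,5,8,8a-hexahydronaphthalen-4a-ol | C=C(CO[Si](c1ccccc1)(c2ccccc2)C(C)(C)C)[C@@H]3[C@@]4(OC(C)(C)OC)CC(C)=CC[C@@]4(O)C(C)=CC3(OC)OC | intermediate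
17 | (1R,4aR,8aS)-1-{3-[(tert-butyldiphenylsilyl)oxy]prop-1-en-2-yl}-4a,8a-dihydroxy-4,7-dimethyl-4a,5,8,8a-tetrahydronaphthalen-2(1H)-one | C=C(CO[Si](c1ccccc1)(c2ccccc2)C(C)(C)C)[C@@H]3[C@@]4(O)CC(C)=CC[C@@]4(O)C(C)=CC3=O | intermediate
18 | (1S,2S,4aR,8aS)-1-{3-[(tert-butyldiphenylsilyl)oxy]prop-1-en-2-yl}-4,7-dimethyl-1,2,4a,5,8,8a-hexahydronaphthalene-2,4a,8a-triol | C=C(CO[Si](c1ccccc1)(c2ccccc2)C(C)(C)C)[C@@H]3[C@@]4(O)CC(C)=CC[C@@]4(O)C(C)=C[C@@H]3O | intermediate
19 | (1S,2S,4aR,8aS)-2-[(tert-butyldimethylsilyl)oxy]-1-{3-[(tert-butyldiphenylsilyl)oxy]prop-1-en-2-yl}-4,7-dimethyl-1,2,4a,5,8,8a-hexahydronaphthalene-4a,8a-diol | C=C(CO[Si](c1ccccc1)(c2ccccc2)C(C)(C)C)[C@@H]3[C@@]4(O)CC(C)=CC[C@@]4(O)C(C)=C[C@@H]3O[Si](C)(C)C(C)(C)C | intermediate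
20 | cyclic diacetoxylead 4a,8a-diolate of 19 (five-membered O–Pb–O ring across C3 and C8) | C=C(CO[Si](c1ccccc1)(c2ccccc2)C(C)(C)C)[C@@H]3[C@@]45CC(C)=CC[C@@]4(O[Pb](OC(C)=O)(OC(C)=O)O5)C(C)=C[C@@H]3O[Si](C)(C)C(C)(C)C | intermediate
21 | (4Z,1(10)Z,6S,7S)-6-[(tert-butyldimethylsilyl)oxy]-12-[(tert-butyldiphenylsilyl)oxy]germacra-1(10),4,11(13)-triene-3,8-dione | CC(C)(C)[Si](C)(C)O[C@H]1/C=C(/C)C(=O)C/C=C(/C)CC(=O)[C@H]1C(=C)CO[Si](c2ccccc2)(c3ccccc3)C(C)(C)C | intermediate
22 | (4Z,1(10)Z,6S,7R,8R)-6-[(tert-butyldimethylsilyl)oxy]-12-[(tert-butyldiphenylsilyl)oxy]-8-hydroxygermacra-1(10),4,11(13)-trien-3-one | CC(C)(C)[Si](C)(C)O[C@H]1/C=C(/C)C(=O)C/C=C(/C)C[C@@H](O)[C@H]1C(=C)CO[Si](c2ccccc2)(c3ccccc3)C(C)(C)C | intermediate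
23 | O8-triphenylphosphonium derivative of 22 as its 3-methylbutanoate salt | CC(C)(C)[Si](C)(C)O[C@H]1/C=C(/C)C(=O)C/C=C(/C)C[C@@H](O[P+](c4ccccc4)(c5ccccc5)c6ccccc6)[C@H]1C(=C)CO[Si](c2ccccc2)(c3ccccc3)C(C)(C)C.CC(C)CC(=O)[O-] | intermediate
24 | (4Z,1(10)Z,6S,7R,8S)-6-[(tert-butyldimethylsilyl)oxy]-12-[(tert-butyldiphenylsilyl)oxy]-8-(3-methylbutanoyloxy)germacra-1(10),4,11(13)-trien-3-one | CC(C)(C)[Si](C)(C)O[C@H]1/C=C(/C)C(=O)C/C=C(/C)C[C@H](OC(=O)CC(C)C)[C@H]1C(=C)CO[Si](c2ccccc2)(c3ccccc3)C(C)(C)C | intermediate
25 | (4Z,1(10)Z,3R,6S,7R,8S)-6-[(tert-butyldimethylsilyl)oxy]-12-[(tert-butyldiphenylsilyl)oxy]-3-hydroxygermacra-1(10),4,11(13)-trien-8-yl 3-methylbutanoate | CC(C)(C)[Si](C)(C)O[C@H]1/C=C(/C)[C@H](O)C/C=C(/C)C[C@H](OC(=O)CC(C)C)[C@H]1C(=C)CO[Si](c2ccccc2)(c3ccccc3)C(C)(C)C | intermediate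
26 | (4Z,1(10)Z,3R,6S,7R,8S)-3-acetoxy-6-[(tert-butyldimethylsilyl)oxy]-12-[(tert-butyldiphenylsilyl)oxy]germacra-1(10),4,11(13)-trien-8-yl 3-methylbutanoate | CC(C)(C)[Si](C)(C)O[C@H]1/C=C(/C)[C@H](OC(C)=O)C/C=C(/C)C[C@H](OC(=O)CC(C)C)[C@H]1C(=C)CO[Si](c2ccccc2)(c3ccccc3)C(C)(C)C | intermediate
27 | (4Z,1(10)Z,3R,6S,7S,8S)-3-acetoxy-6,12-dihydroxygermacra-1(10),4,11(13)-trien-8-yl 3-methylbutanoate | O[C@H]1/C=C(/C)[C@H](OC(C)=O)C/C=C(/C)C[C@H](OC(=O)CC(C)C)[C@H]1C(=C)CO | intermediate
28 | (4Z,1(10)Z,3R,6S,7S,8S)-3-acetoxy-6-hydroxy-12-oxogermacra-1(10),4,11(13)-trien-8-yl 3-methylbutanoate | O[C@H]1/C=C(/C)[C@H](OC(C)=O)C/C=C(/C)C[C@H](OC(=O)CC(C)C)[C@H]1C(=C)C=O | intermediate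
29 | 6,12-lactol of 28 (cis-fused 2-hydroxy-3-methylenetetrahydrofuran; both C12 epimers) | C=C1C(O)O[C@H]2/C=C(/C)[C@H](OC(C)=O)C/C=C(/C)C[C@H](OC(=O)CC(C)C)[C@@H]12 | intermediate
30 | (4Z,1(10)Z,3R,6S,7R,8S)-3-acetoxy-8-(3-methylbutanoyloxy)germacra-1(10),4,11(13)-trien-12,6-olide | C=C1C(=O)O[C@H]2/C=C(/C)[C@H](OC(C)=O)C/C=C(/C)C[C@H](OC(=O)CC(C)C)[C@@H]12 | intermediate
31 | CNP0157657.2, (1R,3R,6S,7R,8S,10S,4Z)-3-acetoxy-1,10-epoxy-8-(3-methylbutanoyloxy)germacra-4,11(13)-dien-12,6-olide | C=C1C(=O)O[C@H]2/C=C(/C)[C@H](OC(C)=O)C[C@H]3O[C@@]3(C)C[C@H](OC(=O)CC(C)C)[C@@H]12 | target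

## Step count and least certain steps

Total: 20 steps. Longest linear sequence: 19 steps (from 3 through steps 2–20); the branch from 1 joins at step 4.

**Step 13 (key step).** The cleavage itself is reliable. The danger is loss of the dione as it forms or during isolation: transannular aldol reaction, enolisation at C7 with epimerisation, migration of C1=C10 into conjugation, or elimination of silanol. Formation of the cyclic lead ester may also be slow if the silyloxy group on C6 crowds O8. The fallback changes what is isolated. Starting from 19, the cleavage is run at −40 °C in CH2Cl2/MeOH and NaBH4 is added to the same flask at −78 °C, so that 21 is reduced as it forms and never concentrated. No new compound arises (F0), and the route is rejoined at 22.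

**Step 11.** Facial selectivity may be poor or reversed, by axial attack or by hydride delivery from the neighbouring alkoxide, and the lithium alkoxide of the β-hydroxy ketone may undergo retro-aldol opening. The fallback accepts the opposite sense and inverts. From 17, Luche reduction (NaBH4, CeCl3·7H2O, MeOH, −78 °C) should give the 6R triol F1. A Mitsunobu reaction with 4-nitrobenzoic acid then gives the inverted 4-nitrobenzoate F2, and K2CO3 in MeOH returns 18.

**Step 14.** The ten-membered ring is mobile, so hydride may arrive on the other face or without preference, and some enone reduction may compete. If the other face is attacked, the product is the 8S alcohol F3. Starting from 21, F3 is esterified with retention (3-methylbutanoic anhydride, DMAP, CH2Cl2) and the route is rejoined at 24, without the inversion of step 15.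

**Step 15.** The activated alcohol may eliminate toward the conjugated dienes (allylic hydrogens at C7 and C9), or substitution at the hindered C8 may not occur. The fallback avoids substitution at C8 and uses reagent control.

- From 21, (S)-2-methyl-CBS-oxazaborolidine and catecholborane at −78 °C should reduce the enone alone, giving the 3R hydroxy ketone F4.
- Acetylation gives the keto acetate F5.
- The (R)-oxazaborolidine with catecholborane at −20 °C should then set C8, giving the 8S alcohol F6.
- Acylation with 3-methylbutanoic anhydride and DMAP rejoins the route at 26.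

**Step 16.** The catalyst may be mismatched with the facial bias of the ring, eroding selectivity, or conjugate reduction may intervene. The fallback uses substrate control and inversion: from 24, Luche reduction should favour the 3S alcohol F7, and a Mitsunobu reaction with acetic acid would give 26 directly.

**Step 20.** The peracid may attack the other face of C1=C10, or compete at C4=C5. The fallback reverses the facial outcome through a halohydrin. From 30, N-bromosuccinimide in aqueous THF delivers bromine to the same accessible face and water to C10 from the opposite face, giving the bromohydrin F8. K2CO3 in MeOH at 0 °C then closes the epoxide on the face that the peracid avoided, and the route is rejoined at 31.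

## Further compounds

F0 | step 13 | none | none
F1 | step 11 | (1S,2R,4aR,8aS)-1-{3-[(tert-butyldiphenylsilyl)oxy]prop-1-en-2-yl}-4,7-dimethyl-1,2,4a,5,8,8a-hexahydronaphthalene-2,4a,8a-triol (6R epimer of 18) | C=C(CO[Si](c1ccccc1)(c2ccccc2)C(C)(C)C)[C@@H]3[C@@]4(O)CC(C)=CC[C@@]4(O)C(C)=C[C@H]3O
F2 | step 11 | 4-nitrobenzoate of 18 at O6 (6S) | C=C(CO[Si](c1ccccc1)(c2ccccc2)C(C)(C)C)[C@@H]3[C@@]4(O)CC(C)=CC[C@@]4(O)C(C)=C[C@@H]3OC(=O)c5ccc(cc5)[N+](=O)[O-]
F3 | step 14 | (4Z,1(10)Z,6S,7R,8S)-6-[(tert-butyldimethylsilyl)oxy]-12-[(tert-butyldiphenylsilyl)oxy]-8-hydroxygermacra-1(10),4,11(13)-trien-3-one | CC(C)(C)[Si](C)(C)O[C@H]1/C=C(/C)C(=O)C/C=C(/C)C[C@H](O)[C@H]1C(=C)CO[Si](c2ccccc2)(c3ccccc3)C(C)(C)C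
F4 | step 15 | (4Z,1(10)Z,3R,6S,7S)-6-[(tert-butyldimethylsilyl)oxy]-12-[(tert-butyldiphenylsilyl)oxy]-3-hydroxygermacra-1(10),4,11(13)-trien-8-one | CC(C)(C)[Si](C)(C)O[C@H]1/C=C(/C)[C@H](O)C/C=C(/C)CC(=O)[C@H]1C(=C)CO[Si](c2ccccc2)(c3ccccc3)C(C)(C)C
F5 | step 15 | (4Z,1(10)Z,3R,6S,7S)-3-acetoxy-6-[(tert-butyldimethylsilyl)oxy]-12-[(tert-butyldiphenylsilyl)oxy]germacra-1(10),4,11(13)-trien-8-one | CC(C)(C)[Si](C)(C)O[C@H]1/C=C(/C)[C@H](OC(C)=O)C/C=C(/C)CC(=O)[C@H]1C(=C)CO[Si](c2ccccc2)(c3ccccc3)C(C)(C)C
F6 | step 15 | (4Z,1(10)Z,3R,6S,7R,8S)-3-acetoxy-6-[(tert-butyldimethylsilyl)oxy]-12-[(tert-butyldiphenylsilyl)oxy]germacra-1(10),4,11(13)-trien-8-ol | CC(C)(C)[Si](C)(C)O[C@H]1/C=C(/C)[C@H](OC(C)=O)C/C=C(/C)C[C@H](O)[C@H]1C(=C)CO[Si](c2ccccc2)(c3ccccc3)C(C)(C)C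
F7 | step 16 | (4Z,1(10)Z,3S,6S,7R,8S)-6-[(tert-butyldimethylsilyl)oxy]-12-[(tert-butyldiphenylsilyl)oxy]-3-hydroxygermacra-1(10),4,11(13)-trien-8-yl 3-methylbutanoate | CC(C)(C)[Si](C)(C)O[C@H]1/C=C(/C)[C@@H](O)C/C=C(/C)C[C@H](OC(=O)CC(C)C)[C@H]1C(=C)CO[Si](c2ccccc2)(c3ccccc3)C(C)(C)C
F8 | step 20 | (1S,3R,6S,7R,8S,10S,4Z)-3-acetoxy-1-bromo-10-hydroxy-8-(3-methylbutanoyloxy)germacra-4,11(13)-dien-12,6-olide | C=C1C(=O)O[C@H]2/C=C(/C)[C@H](OC(C)=O)C[C@H](Br)[C@@](C)(O)C[C@H](OC(=O)CC(C)C)[C@@H]12
A1 | alternative 1 | thirteen-membered α-tributylstannyl ether (C8–O–C13) with C7=C11 in a 2,5-dihydrofuran, C3 silyl ether | CCCC[Sn](CCCC)(CCCC)[C@@H]1OCC2=C[C@@H](OC2)/C=C(/C)[C@H](O[Si](C)(C)C(C)(C)C)C/C=C(/C)C1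
A2 | alternative 1 | ten-membered C8 alcohol fused to a 3-methylenetetrahydrofuran, C3 silyl ether | C1O[C@H]2/C=C(/C)[C@H](O[Si](C)(C)C(C)(C)C)C/C=C(/C)C[C@H](O)[C@H]2C1=C
A3 | alternative 2 | cis-fused hydroazulene: C6 tertiary alcohol, C10 methyl, C1 mesylate, C3 PMB ether, C8 silyl ether, C4=C5 alkene | C[C@]12C[C@H](O[Si](C)(C)C(C)(C)C)C[C@@]1(O)C=C(C)[C@H](OCc3ccc(OC)cc3)C[C@H]2OS(C)(=O)=O
A4 | alternative 2 | (Z,Z)-cyclodeca-2,6-dienone (C6 ketone) with C3 PMB ether and C8 silyl ether | O=C1/C=C(/C)[C@H](OCc2ccc(OC)cc2)C/C=C(/C)C[C@H](O[Si](C)(C)C(C)(C)C)C1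
A5 | alternative 3 | 1-[(Z)-2-(4-methoxybenzyloxy)ethenyl]-3-methyl-4-(tert-butyldimethylsilyloxy)-6-(prop-1-en-2-yl)cyclohex-2-en-1-ol, alkenyl and isopropenyl cis | O[C@]1(/C=C\OCc2ccc(OC)cc2)C=C(C)[C@H](O[Si](C)(C)C(C)(C)C)C[C@H]1C(C)=C
A6 | alternative 3 | (Z,Z)-cyclodeca-2,6-dienone (C6 ketone) with C3 silyl ether and C8 PMB ether | O=C1/C=C(/C)[C@H](O[Si](C)(C)C(C)(C)C)C/C=C(/C)C[C@H](OCc2ccc(OC)cc2)C1
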